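I have no constants for this flask yet, only readings, so I read one from the earlier runs and ask what it says about the flask, where 0.150 M of capture agent meets 1.5 M of substrate in 4 portions.

| setting | Friday's | Thursday's | Wednesday's | flask |
|---|---|---|---|---|
| substrate | 1.5 M (in portions, 4) | 1.5 M (in portions, 4) | 0.75 M (in portions, 4) | 1.5 M (in portions, 4) |
| capture agent | 0.21 M | 0.33 M | 0.15 M | 0.150 M |
| remark | run made earlier; portions every 5.0 h | run made earlier; portions every 5.0 h | run made earlier; portions every 5.0 h | the portions of substrate follow each other after 5.0 h, the first at the start |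
| time |  |  |  | 15 d |

| run | time / d | product / % | intermediate C / % | substrate / % |
|---|---|---|---|---|
| Friday's | 1.25 | 4 | 10 | 36 |
| Friday's | 2.50 | 17 | 18 | 27 |
| Friday's | 4.00 | 33 | 16 | 22 |
| Friday's | 8.00 | 59 | 10 | 11 |
| Friday's | 15.0 | 86 | 7 | 2 |
| Thursday's | 1.25 | 8 | 16 | 35 |
| Thursday's | 4.00 | 34 | 18 | 18 |
| Thursday's | 8.00 | 61 | 12 | 9 |
| Thursday's | 10.0 | 70 | 10 | 6 |
| Thursday's | 15.0 | 81 | 5 | 5 |
| Wednesday's | 1.25 | 7 | 14 | 39 |
| Wednesday's | 2.50 | 20 | 18 | 27 |
| Wednesday's | 4.00 | 39 | 18 | 19 |
| Wednesday's | 8.00 | 60 | 11 | 9 |
| Wednesday's | 15.0 | 81 | 4 | 5 |

(scatter of a reading: 1.5 percentage points)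

- the analysis behind the earlier runs scatters by 1.5 percentage points, standard deviation
- the reaction counts as stopped when no species that holds the substrate changes by six tenths of a point or more over the second half of the time

1. which holds at 15 d: what has brought the reaction to rest, or that it has not come to rest (forward and back rates have come level / all of the substrate has reacted / it is still moving)
2. how much product there is at 15 d, in percent of the substrate charged
3. how much intermediate C there is at 15 d, in percent of the substrate charged

I solve the two ends and join them. At the early end, the last portion goes in at 0.625 d, and at the first reading, 1.25 d, Friday's run has 4 % product and Thursday's has 8 %. At the late end, I take the shortfall, the part of the charge that is not product. Averaged over the runs, it goes from 40.0 % at 8.00 d to 17.3 % at 15.0 d: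

half-life of the shortfall = 7.00 d × ln(2) / ln(40.0 % / 17.3 %) = 5.80 d

This is the shortfall half-life, the time in which the part of the charge that is not product halves, with the tail treated as pseudo-first-order.

Now I turn the question round. To count as stopped, the flask needs product to change by less than 0.6 points over the last 7.50 d. In that time the shortfall loses 59.2 % of itself, so:

shortfall needed at mid-time ≈ 0.6 points / 59.2 % ≈ 1 point

The runs read 40.0 % on average at 8.00 d, near mid-time. I therefore expect the flask still to be moving, with product near 82.7 % and intermediate C near 5.33 %, the run averages. The reading to watch is product at mid-time.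

The forecast says it is still moving, with 82 % product and 6 % intermediate C, and expects that “the runs converge later”.

The flask gives it is still moving, with 83.0 % product and 5.02 % intermediate C. Raised alone, with the other amounts and the time held, capture agent moves product by 5 points at 0.489 M, against the flask's 0.150 M. Carrying the flask's 59.3 % product at 7.50 d forward with the shortfall half-life of 5.80 d gives 83.4 % at 15 d.

    substrate ⇌ intermediate A (K = 0.890, k = 0.00700 min⁻¹)
    capture agent + intermediate B → trapped intermediate (k = 1.60 × 10⁻⁴ M⁻¹ min⁻¹)
    substrate ⇌ intermediate C (K = 0.840, k = 2.50 × 10⁻⁴ min⁻¹)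
    intermediate A → intermediate B (k = 3.20 × 10⁻⁴ min⁻¹)
    intermediate B → product (k = 7.10 × 10⁻⁴ min⁻¹)

Read at 6.0 d, the same flask should by that half-life hold 51.3 % product, counting back from mid-time. The computed value is 50.8 %.

The earlier runs and the new flask were computed from invented constants; scatter was added.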